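**Retrosynthetic overview**
1. Last bond: ester C1–O/C1′ between the decalin alcohol (C20 core) and the complete, protected tetraene acid (C19 acyl part); one fluoride step then removes all silicon groups.
2. Side chain: Stille bond C7′–C8′ between a dienylstannane acid (C2′/C3′ from an anti-aldol) and a (2E,4Z)-5-iodo-dienoate.
3. Decalin: ring A and ring B close together in one intramolecular furan Diels–Alder reaction of a 5-methylfuran tethered to an (E)-2-methyl-2-ene-1,4-dione; this sets C7, C8 and C8a, and the furan oxygen becomes the C7 hydroxyl.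
4. The oxygen bridge is then opened (C4 ketone, SmI2), the C4=C4a/C5=C6 diene comes from a dienyl triflate, C1–OH from hydride reduction, and the 3-hydroxypropanoyl group from a formaldehyde aldol on the C8 acetyl.
5. The tether comes from 5-methylfurfural by catalytic syn-crotylboration (C3, C4) and a Nozaki–Hiyama–Kishi coupling with an iodo-enone.

Assumption: numbering is decalin C1–C8a (C1 = ester carbinol), C9–C11 = acyl chain on C8, side chain C1′–C12′ from the ester carbonyl; the recoverable oxazolidinone and other atom-donating reagents are handled as reagents.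

**Iodo-enone**

Step 1
Reactants: 1 but-3-yn-2-ol (racemic)
Product: 3 (E)-4-iodo-3-methylbut-3-en-2-ol, via vinylalane 2 (not isolated)
Conditions: Me3Al (3 equiv), Cp2ZrCl2 (0.25 equiv), CH2Cl2, 0 °C to rt; then I2, THF, −30 °C; aqueous work-up
Reagents that add atoms: trimethylaluminium C[Al](C)C; iodine II
Why: Negishi carboalumination adds CH3 (internal carbon) and Al (terminal carbon) syn across the alkyne and iodinolysis with retention gives the E iodide (iodine trans to the carbinol carbon); the racemic carbinol is oxidised next.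

Step 2
Reactants: 3 (E)-4-iodo-3-methylbut-3-en-2-ol
Product: 4 (E)-4-iodo-3-methylbut-3-en-2-one
Conditions: MnO2, CH2Cl2, rt
Reagents that add atoms: none
Why: Allylic alcohol oxidation with MnO2 leaves the vinyl iodide and the E geometry (acetyl cis to H) untouched.

**Decalin alcohol**

Step 3
Reactants: 5 5-methylfuran-2-carbaldehyde
Product: 7 (1R,2S)-2-methyl-1-(5-methylfuran-2-yl)but-3-en-1-ol, via pinacol borate ester 6 (not isolated)
Conditions: (Z)-crotylboronic acid pinacol ester (1.2 equiv), (R)-3,3′-bis(2,4,6-triisopropylphenyl)-1,1′-binaphthyl-2,2′-diyl hydrogen phosphate (5 mol %), toluene, −30 °C; aq. NaHCO3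
Reagents that add atoms: (Z)-crotylboronic acid pinacol ester C/C=C\CB1OC(C)(C)C(C)(C)O1
Why: Chiral phosphoric acid-catalysed crotylboration through a closed chair transition state gives the syn adduct from the Z boronate, and the (R)-catalyst is chosen for the aldehyde face that gives 1R (to be confirmed on 7; the (S)-catalyst is used if the sense is opposite), so C4 (R) and the lasting C3 methyl centre (S) are set here.

Step 4
Reactants: 7 (1R,2S)-2-methyl-1-(5-methylfuran-2-yl)but-3-en-1-ol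
Product: 8 tert-butyl(dimethyl){[(1R,2S)-2-methyl-1-(5-methylfuran-2-yl)but-3-en-1-yl]oxy}silane
Conditions: TBSCl, imidazole, DMF, rt
Reagents that add atoms: tert-butyldimethylsilyl chloride CC(C)(C)[Si](C)(C)Cl
Why: Standard silylation; the bulky silyl ether resists the later Lewis acid and sits equatorial in the cycloaddition.

Step 5
Reactants: 8 silyl ether
Product: 10 (3S,4R)-4-(tert-butyldimethylsilyloxy)-3-methyl-4-(5-methylfuran-2-yl)butan-1-ol, via B-alkyl-9-BBN adduct 9 (not isolated)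
Conditions: 9-borabicyclo[3.3.1]nonane, THF, 0 °C to rt; then NaOH, H2O2, 0 °C
Reagents that add atoms: hydrogen peroxide OO
Why: Brown hydroboration–oxidation adds anti-Markovnikov to the terminal alkene only (the 2,5-dialkylfuran is inert) and gives the primary alcohol, the future C1.

Step 6
Reactants: 10 primary alcohol
Product: 11 (3S,4R)-4-(tert-butyldimethylsilyloxy)-3-methyl-4-(5-methylfuran-2-yl)butanal
Conditions: Dess–Martin periodinane, NaHCO3, CH2Cl2, 0 °C to rt
Reagents that add atoms: none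
Why: Buffered Dess–Martin oxidation gives the aldehyde; its α-carbon is CH2, so no stereocentre can epimerise.

Step 7
Reactants: 11 aldehyde; 4 (E)-4-iodo-3-methylbut-3-en-2-one
Product: 13 (3E,7S,8R)-8-(tert-butyldimethylsilyloxy)-5-hydroxy-3,7-dimethyl-8-(5-methylfuran-2-yl)oct-3-en-2-one (C5 epimers), via vinylchromium dichloride 12 (not isolated)
Conditions: CrCl2 (4 equiv), NiCl2 (1 mol %), DMSO/THF, rt
Reagents that add atoms: none
Why: Nozaki–Hiyama–Kishi coupling forms the vinylchromium species with retention of geometry and adds it to the aldehyde only (the ketone of 4 is untouched), joining C1 to C8a; the new carbinol is oxidised next.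

Step 8
Reactants: 13 allylic alcohol
Product: 14 (3E,7S,8R)-8-(tert-butyldimethylsilyloxy)-3,7-dimethyl-8-(5-methylfuran-2-yl)oct-3-ene-2,5-dione
Conditions: Dess–Martin periodinane, NaHCO3, CH2Cl2, 0 °C; used at once
Reagents that add atoms: none
Why: Dess–Martin oxidation of the allylic alcohol gives the doubly activated (E)-2-methyl-2-ene-1,4-dione dienophile with fixed geometry.

Step 9
Reactants: 14 enedione
Product: 15 (3S,4R,4aS,7R,8R,8aR)-8-acetyl-4-(tert-butyldimethylsilyloxy)-3,7,8-trimethyl-3,4,8,8a-tetrahydro-2H-4a,7-epoxynaphthalen-1(7H)-one (bridge O, C8 methyl and the C8a–C1 bond on one face; acetyl and H-8a on the other)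
Conditions: Me2AlCl (1.1 equiv), CH2Cl2, −78 to −30 °C; aq. NaHCO3
Reagents that add atoms: none
Why: In this Lewis acid-promoted intramolecular furan Diels–Alder reaction the four-atom tether must lie exo (syn to the oxygen bridge), so the E dienophile puts the C8 methyl syn and the acetyl and H-8a anti to the bridge, and the chair-like tether with equatorial C3 methyl and C4 silyloxy groups selects the face, which sets C7 (R), C8 (R) and C8a correctly relative to C3 (expected, not guaranteed, so the relative configuration of 15 is confirmed by NOE before going on).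

Step 10
Reactants: 15 tricyclic diketone
Product: 16 (1S,3S,4R,4aS,7R,8R,8aS)-8-acetyl-4-(tert-butyldimethylsilyloxy)-3,7,8-trimethyl-1,2,3,4,4a,7,8,8a-octahydro-4a,7-epoxynaphthalen-1-ol
Conditions: LiBH(s-Bu)3 (1.1 equiv), THF, −78 °C
Reagents that add atoms: none
Why: Axial attack on the ring ketone is blocked by the syn-axial oxygen bridge, so the bulky hydride attacks equatorially and gives the axial 1S alcohol cis to the C8a–C8 bond, while the acetyl on the quaternary carbon is too hindered to be reduced at −78 °C.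

Step 11
Reactants: 16 alcohol
Product: 17 allyl carbonate of 16 at C1–O
Conditions: allyl chloroformate, pyridine, 4-(dimethylamino)pyridine (cat.), CH2Cl2, 0 °C to rt
Reagents that add atoms: allyl chloroformate C=CCOC(Cl)=O
Why: Carbonate formation protects C1–OH through the oxidation and enolate steps and is chosen because it is removed in the palladium step 17.

Step 12
Reactants: 17 allyl carbonate
Product: 18 allyl (1S,3S,4R,4aS,7R,8R,8aS)-8-acetyl-4-hydroxy-3,7,8-trimethyl-1,2,3,4,4a,7,8,8a-octahydro-4a,7-epoxynaphthalen-1-yl carbonate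
Conditions: HF·pyridine, pyridine, THF, 0 °C to rt
Reagents that add atoms: none
Why: Buffered fluoride desilylation frees the C4 hydroxyl without touching carbonate, ketone or bridge, and staying at or below rt avoids retro-Diels–Alder cleavage.

Step 13
Reactants: 18 C4 alcohol
Product: 19 allyl (1S,3S,4aS,7R,8R,8aS)-8-acetyl-3,7,8-trimethyl-4-oxo-1,2,3,4,4a,7,8,8a-octahydro-4a,7-epoxynaphthalen-1-yl carbonate
Conditions: Dess–Martin periodinane, NaHCO3, CH2Cl2, rt
Reagents that add atoms: none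
Why: Dess–Martin oxidation gives the α-alkoxy ketone needed to open the bridge reductively.

Step 14
Reactants: 19 α-alkoxy ketone
Product: 20 allyl (1S,3S,7R,8R,8aS)-8-acetyl-7-hydroxy-3,7,8-trimethyl-4-oxo-1,2,3,4,4a,7,8,8a-octahydronaphthalen-1-yl carbonate (β,γ-enone, C4a epimers)
Conditions: SmI2 (2.2 equiv), THF/MeOH, −78 °C
Reagents that add atoms: none
Why: SmI2 reduction of an α-alkoxy ketone cleaves only the C4a–O bond α to the ketyl, so the bridge oxygen stays on C7 as the tertiary hydroxyl with the configuration set in step 9, and isolated ketones are not reduced at −78 °C.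

Step 15
Reactants: 20 hydroxy ketone
Product: 21 C7 trimethylsilyl ether of 20
Conditions: Me3SiOTf, 2,6-lutidine, CH2Cl2, −78 °C
Reagents that add atoms: trimethylsilyl trifluoromethanesulfonate C[Si](C)(C)OS(=O)(=O)C(F)(F)F
Why: Silylation of the tertiary alcohol blocks retro-aldol cleavage (C7 alkoxide/C9 ketone) in the base steps that follow.

Step 16
Reactants: 21 silyl ether ketone
Product: 23 allyl (1S,3S,7R,8R,8aS)-8-acetyl-3,7,8-trimethyl-4-(trifluoromethylsulfonyloxy)-7-(trimethylsilyloxy)-1,2,3,7,8,8a-hexahydronaphthalen-1-yl carbonate, via potassium dienolate 22 (not isolated)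
Conditions: KN(SiMe3)2 (1.1 equiv), THF, −78 °C, 45 min; then PhNTf2, −78 to −40 °C
Reagents that add atoms: N-phenylbis(trifluoromethanesulfonimide) O=S(=O)(N(c1ccccc1)S(=O)(=O)C(F)(F)F)C(F)(F)F
Why: H-4a is α to the ketone and allylic and therefore the most acidic proton, so the extended dienolate forms and enolate O-triflation gives the C4=C4a/C5=C6 dienyl triflate regiospecifically while C3 keeps its configuration.

Step 17
Reactants: 23 dienyl triflate
Product: 25 (1S,3S,7R,8R,8aS)-8-acetyl-3,7,8-trimethyl-7-(trimethylsilyloxy)-1,2,3,7,8,8a-hexahydronaphthalen-1-ol, via hydroxy dienyl triflate 24 (not isolated)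
Conditions: Pd(OAc)2 (5 mol %), PPh3 (10 mol %), HCO2H (3 equiv), Et3N (5 equiv), DMF, 40 °C
Reagents that add atoms: none
Why: Palladium-catalysed formate reduction of the vinyl triflate gives the conjugated diene without alkene migration, and the same zerovalent palladium/formate system removes the allyl carbonate (Tsuji–Trost deallylation) to free C1–OH; excess Et3N keeps the medium non-acidic.

Step 18
Reactants: 25 methyl ketone
Product: 27 (1S,3S,7R,8R,8aS)-8-(3-hydroxypropanoyl)-3,7,8-trimethyl-7-(trimethylsilyloxy)-1,2,3,7,8,8a-hexahydronaphthalen-1-ol, via dilithium enolate alkoxide 26 (not isolated)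
Conditions: LiN(i-Pr)2 (2.2 equiv), THF, −78 °C; then monomeric CH2O in THF, −78 °C; pH 7 buffer
Reagents that add atoms: formaldehyde C=O
Why: C8 is quaternary, so the acetyl methyl is the only enolisable site and the kinetic enolate aldol with formaldehyde builds the 3-hydroxypropanoyl group; the C7 silyl ether prevents retro-aldol.

Step 19
Reactants: 27 diol
Product: 28 (1S,3S,7R,8R,8aS)-3,7,8-trimethyl-8-[3-(triethylsilyloxy)propanoyl]-7-(trimethylsilyloxy)-1,2,3,7,8,8a-hexahydronaphthalen-1-ol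
Conditions: Et3SiCl (1.05 equiv), imidazole, CH2Cl2, −40 °C
Reagents that add atoms: chlorotriethylsilane CC[Si](Cl)(CC)CC
Why: The primary hydroxyl is silylated far faster than the hindered axial C1 hydroxyl, which is left as the only free hydroxyl for the esterification.

**Iodo-dienoate**

Step 20
Reactants: 29 but-2-yn-1-ol
Product: 31 (Z)-3-iodobut-2-en-1-ol, via cyclic vinylalanate 30 (not isolated)
Conditions: NaAlH2(OCH2CH2OMe)2, THF, 0 °C to rt; then I2, −78 to 0 °C
Reagents that add atoms: iodine II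
Why: Hydroxyl-directed trans-hydroalumination puts Al on C3 in a cyclic alanate and iodinolysis with retention gives the Z iodide (iodine cis to CH2OH), the geometry of the 8′Z alkene.

Step 21
Reactants: 31 (Z)-3-iodobut-2-en-1-ol
Product: 32 (Z)-3-iodobut-2-enal
Conditions: MnO2, CH2Cl2, rt; used fresh
Reagents that add atoms: none
Why: Neutral MnO2 allylic oxidation does not isomerise the Z iodo-enal.

Step 22
Reactants: 32 (Z)-3-iodobut-2-enal
Product: 33 ethyl (2E,4Z)-5-iodohexa-2,4-dienoate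
Conditions: Ph3P=CHCO2Et, CH2Cl2, rt
Reagents that add atoms: ethyl (triphenylphosphoranylidene)acetate CCOC(=O)C=P(c1ccccc1)(c1ccccc1)c1ccccc1
Why: Wittig olefination with the stabilised ylide gives the 2E alkene and leaves the Z iodoalkene unchanged.

Step 23
Reactants: 33 ethyl ester
Product: 34 (2E,4Z)-5-iodohexa-2,4-dienoic acid
Conditions: LiOH, THF/H2O, rt; then 1 M HCl to pH 3
Reagents that add atoms: lithium hydroxide [Li+].[OH-]
Why: Saponification of the unhindered dienoate leaves the vinyl iodide intact.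

Step 24
Reactants: 34 acid
Product: 36 2-(trimethylsilyl)ethyl (2E,4Z)-5-iodohexa-2,4-dienoate, via O-acylisourea 35 (not isolated)
Conditions: N,N′-dicyclohexylcarbodiimide, 4-(dimethylamino)pyridine (cat.), 2-(trimethylsilyl)ethanol, CH2Cl2, 0 °C to rt
Reagents that add atoms: 2-(trimethylsilyl)ethanol C[Si](C)(C)CCO
Why: Steglich esterification installs a fluoride-labile ester that masks C12′ during both coupling steps.

**Stannane acid and side chain**

Step 25
Reactants: 37 prop-2-yn-1-ol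
Product: 38 (E)-3-(tributylstannyl)prop-2-en-1-ol
Conditions: Bu3SnH, azobis(isobutyronitrile) (cat.), neat, 80 °C; chromatography
Reagents that add atoms: tributyltin hydride CCCC[SnH](CCCC)CCCC
Why: Radical hydrostannation of the terminal alkyne gives mainly the thermodynamically favoured E β-stannyl alcohol.

Step 26
Reactants: 38 stannyl allylic alcohol
Product: 39 (E)-3-(tributylstannyl)prop-2-enal
Conditions: MnO2, CH2Cl2, rt
Reagents that add atoms: none
Why: MnO2 allylic oxidation leaves the vinylstannane intact.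

Step 27
Reactants: 39 stannyl enal
Product: 40 (2E,4E)-2-methyl-5-(tributylstannyl)penta-2,4-dienal
Conditions: Ph3P=C(CH3)CHO, toluene, 80 °C
Reagents that add atoms: 2-(triphenylphosphoranylidene)propanal CC(C=O)=P(c1ccccc1)(c1ccccc1)c1ccccc1
Why: Wittig olefination with the stabilised α-methyl ylide gives the E trisubstituted enal.

Step 28
Reactants: 41 propanoyl chloride
Product: 42 (4R)-4-benzyl-3-propanoyl-1,3-oxazolidin-2-one
Conditions: (R)-4-benzyl-1,3-oxazolidin-2-one, Et3N, 4-(dimethylamino)pyridine (cat.), CH2Cl2, 0 °C to rt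
Reagents that add atoms: (R)-4-benzyl-1,3-oxazolidin-2-one O=C1N[C@H](Cc2ccccc2)CO1
Why: N-acylation attaches the recoverable Evans auxiliary.

Step 29
Reactants: 42 N-propanoyl oxazolidinone; 40 stannyl dienal
Product: 44 (4R)-4-benzyl-3-[(2S,3R,4E,6E)-3-hydroxy-2,4-dimethyl-7-(tributylstannyl)hepta-4,6-dienoyl]-1,3-oxazolidin-2-one, via TMS ether 43 (not isolated)
Conditions: MgCl2 (20 mol %), Et3N, Me3SiCl, EtOAc, rt; then MeOH, citric acid (cat.), 0 °C
Reagents that add atoms: none
Why: In the Evans MgCl2-catalysed anti-aldol the chelated Z-enolate reacts through a boat transition state on the face opposite the benzyl group, giving the anti 2′S,3′R adduct with the non-enolisable enal; mild methanolysis removes the O-silyl group.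

Step 30
Reactants: 44 aldol adduct
Product: 45 (4R)-4-benzyl-3-[(2S,3R,4E,6E)-2,4-dimethyl-3-(triethylsilyloxy)-7-(tributylstannyl)hepta-4,6-dienoyl]-1,3-oxazolidin-2-one
Conditions: Et3SiOTf, 2,6-lutidine, CH2Cl2, −78 °C
Reagents that add atoms: triethylsilyl trifluoromethanesulfonate CC[Si](CC)(CC)OS(=O)(=O)C(F)(F)F
Why: Silylation of the allylic alcohol under buffered conditions protects it for the coupling steps and spares the vinylstannane.

Step 31
Reactants: 45 silylated imide
Product: 47 (2S,3R,4E,6E)-2,4-dimethyl-3-(triethylsilyloxy)-7-(tributylstannyl)hepta-4,6-dienoic acid, via lithium peroxycarboxylate 46 (not isolated)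
Conditions: LiOH, H2O2, THF/H2O, 0 °C; then Na2SO3; NaHSO4 to pH 4
Reagents that add atoms: hydrogen peroxide OO
Why: Hydroperoxide attacks the exocyclic imide carbonyl selectively, releasing the auxiliary without C2′ epimerisation, and sulfite reduces the peracid.

Step 32
Reactants: 47 stannane acid; 36 iodo-dienoate
Product: 48 (2S,3R,4E,6E,8Z,10E)-2,4,8-trimethyl-12-oxo-3-(triethylsilyloxy)-12-[2-(trimethylsilyl)ethoxy]dodeca-4,6,8,10-tetraenoic acid
Conditions: PdCl2(MeCN)2 (5 mol %), i-Pr2NEt, DMF, rt, dark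
Reagents that add atoms: none
Why: Stille coupling joins C7′ to C8′ with retention of both alkene geometries, giving the 4E,6E,8Z,10E tetraene; the free acid is carried as its ammonium salt.

**Union and deprotection**

Step 33
Reactants: 48 tetraene acid; 28 decalin alcohol
Product: 50 protected calbistrin D (12′-[2-(trimethylsilyl)ethyl] ester, 3′-O- and 11-O-triethylsilyl, 7-O-trimethylsilyl), via mixed anhydride 49 (not isolated)
Conditions: 2,4,6-trichlorobenzoyl chloride, Et3N, toluene, rt; then 28, 4-(dimethylamino)pyridine, toluene, rt to 40 °C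
Reagents that add atoms: none
Why: In the Yamaguchi esterification the acylpyridinium formed from the mixed anhydride acylates the hindered axial C1–OH, the only free hydroxyl, under conditions mild enough to avoid C2′ epimerisation and β-elimination.

Step 34
Reactants: 50 protected calbistrin D
Product: 51 calbistrin D
Conditions: (Me2N)3S(Me3SiF2) (TASF, 8 equiv), DMF, 0 °C to rt; pH 7 phosphate buffer
Reagents that add atoms: none
Why: This nearly neutral fluoride source cleaves the three silyl ethers and fragments the 2-(trimethylsilyl)ethyl ester in one global deprotection, sparing the C1 ester, the tetraene and the β-hydroxy ketone and touching no stereocentre.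

**Compound list**
1 | but-3-yn-2-ol (racemic) | CC(O)C#C | starting material
2 | dimethyl{(E)-3-[(dimethylalumanyl)oxy]-2-methylbut-1-en-1-yl}alumane | CC(O[Al](C)C)/C(C)=C/[Al](C)C | intermediate (not isolated)
3 | (E)-4-iodo-3-methylbut-3-en-2-ol | CC(O)/C(C)=C/I | intermediate
4 | (E)-4-iodo-3-methylbut-3-en-2-one | CC(=O)/C(C)=C/I | intermediate
5 | 5-methylfuran-2-carbaldehyde | Cc1ccc(C=O)o1 | starting material
6 | 2-{[(1R,2S)-2-methyl-1-(5-methylfuran-2-yl)but-3-en-1-yl]oxy}-4,4,5,5-tetramethyl-1,3,2-dioxaborolane | C=C[C@H](C)[C@@H](OB1OC(C)(C)C(C)(C)O1)c1ccc(C)o1 | intermediate (not isolated)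
7 | (1R,2S)-2-methyl-1-(5-methylfuran-2-yl)but-3-en-1-ol | C=C[C@H](C)[C@@H](O)c1ccc(C)o1 | intermediate
8 | tert-butyl(dimethyl){[(1R,2S)-2-methyl-1-(5-methylfuran-2-yl)but-3-en-1-yl]oxy}silane | C=C[C@H](C)[C@@H](O[Si](C)(C)C(C)(C)C)c1ccc(C)o1 | intermediate
9 | 9-[(3S,4R)-4-(tert-butyldimethylsilyloxy)-3-methyl-4-(5-methylfuran-2-yl)butyl]-9-borabicyclo[3.3.1]nonane | C1CCC2CCCC1B2CC[C@H](C)[C@@H](O[Si](C)(C)C(C)(C)C)c1ccc(C)o1 | intermediate (not isolated)
10 | (3S,4R)-4-(tert-butyldimethylsilyloxy)-3-methyl-4-(5-methylfuran-2-yl)butan-1-ol | OCC[C@H](C)[C@@H](O[Si](C)(C)C(C)(C)C)c1ccc(C)o1 | intermediate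
11 | (3S,4R)-4-(tert-butyldimethylsilyloxy)-3-methyl-4-(5-methylfuran-2-yl)butanal | O=CC[C@H](C)[C@@H](O[Si](C)(C)C(C)(C)C)c1ccc(C)o1 | intermediate
12 | [(E)-2-methyl-3-oxobut-1-en-1-yl]chromium dichloride | CC(=O)/C(C)=C/[Cr](Cl)Cl | intermediate (not isolated)
13 | (3E,7S,8R)-8-(tert-butyldimethylsilyloxy)-5-hydroxy-3,7-dimethyl-8-(5-methylfuran-2-yl)oct-3-en-2-one (C5 epimers) | CC(=O)/C(C)=C/C(O)C[C@H](C)[C@@H](O[Si](C)(C)C(C)(C)C)c1ccc(C)o1 | intermediate
14 | (3E,7S,8R)-8-(tert-butyldimethylsilyloxy)-3,7-dimethyl-8-(5-methylfuran-2-yl)oct-3-ene-2,5-dione | CC(=O)/C(C)=C/C(=O)C[C@H](C)[C@@H](O[Si](C)(C)C(C)(C)C)c1ccc(C)o1 | intermediate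
15 | (3S,4R,4aS,7R,8R,8aR)-8-acetyl-4-(tert-butyldimethylsilyloxy)-3,7,8-trimethyl-3,4,8,8a-tetrahydro-2H-4a,7-epoxynaphthalen-1(7H)-one | O=C1C[C@H](C)[C@@H](O[Si](C)(C)C(C)(C)C)[C@]23O[C@](C)(C=C2)[C@](C)(C(C)=O)[C@@H]13 | intermediate
16 | (1S,3S,4R,4aS,7R,8R,8aS)-8-acetyl-4-(tert-butyldimethylsilyloxy)-3,7,8-trimethyl-1,2,3,4,4a,7,8,8a-octahydro-4a,7-epoxynaphthalen-1-ol | O[C@H]1C[C@H](C)[C@@H](O[Si](C)(C)C(C)(C)C)[C@]23O[C@](C)(C=C2)[C@](C)(C(C)=O)[C@@H]13 | intermediate
17 | allyl carbonate of 16 (C1–O) | C=CCOC(=O)O[C@H]1C[C@H](C)[C@@H](O[Si](C)(C)C(C)(C)C)[C@]23O[C@](C)(C=C2)[C@](C)(C(C)=O)[C@@H]13 | intermediate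
18 | allyl (1S,3S,4R,4aS,7R,8R,8aS)-8-acetyl-4-hydroxy-3,7,8-trimethyl-1,2,3,4,4a,7,8,8a-octahydro-4a,7-epoxynaphthalen-1-yl carbonate | C=CCOC(=O)O[C@H]1C[C@H](C)[C@@H](O)[C@]23O[C@](C)(C=C2)[C@](C)(C(C)=O)[C@@H]13 | intermediate
19 | allyl (1S,3S,4aS,7R,8R,8aS)-8-acetyl-3,7,8-trimethyl-4-oxo-1,2,3,4,4a,7,8,8a-octahydro-4a,7-epoxynaphthalen-1-yl carbonate | C=CCOC(=O)O[C@H]1C[C@H](C)C(=O)[C@]23O[C@](C)(C=C2)[C@](C)(C(C)=O)[C@@H]13 | intermediate
20 | allyl (1S,3S,7R,8R,8aS)-8-acetyl-7-hydroxy-3,7,8-trimethyl-4-oxo-1,2,3,4,4a,7,8,8a-octahydronaphthalen-1-yl carbonate (C4a epimers) | C=CCOC(=O)O[C@H]1C[C@H](C)C(=O)C2C=C[C@@](C)(O)[C@](C)(C(C)=O)[C@@H]12 | intermediate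
21 | 7-O-trimethylsilyl ether of 20 | C=CCOC(=O)O[C@H]1C[C@H](C)C(=O)C2C=C[C@@](C)(O[Si](C)(C)C)[C@](C)(C(C)=O)[C@@H]12 | intermediate
22 | potassium C4 dienolate of 21 | C=CCOC(=O)O[C@H]1C[C@H](C)C([O-])=C2C=C[C@@](C)(O[Si](C)(C)C)[C@](C)(C(C)=O)[C@@H]12.[K+] | intermediate (not isolated)
23 | allyl (1S,3S,7R,8R,8aS)-8-acetyl-3,7,8-trimethyl-4-(trifluoromethylsulfonyloxy)-7-(trimethylsilyloxy)-1,2,3,7,8,8a-hexahydronaphthalen-1-yl carbonate | C=CCOC(=O)O[C@H]1C[C@H](C)C(OS(=O)(=O)C(F)(F)F)=C2C=C[C@@](C)(O[Si](C)(C)C)[C@](C)(C(C)=O)[C@@H]12 | intermediate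
24 | (5S,7S,1R,2R,8aS-type) C1 alcohol of 23: (1S,3S,7R,8R,8aS)-8-acetyl-1-hydroxy-3,7,8-trimethyl-7-(trimethylsilyloxy)-1,2,3,7,8,8a-hexahydronaphthalen-4-yl trifluoromethanesulfonate | O[C@H]1C[C@H](C)C(OS(=O)(=O)C(F)(F)F)=C2C=C[C@@](C)(O[Si](C)(C)C)[C@](C)(C(C)=O)[C@@H]12 | intermediate (not isolated)
25 | (1S,3S,7R,8R,8aS)-8-acetyl-3,7,8-trimethyl-7-(trimethylsilyloxy)-1,2,3,7,8,8a-hexahydronaphthalen-1-ol | O[C@H]1C[C@H](C)C=C2C=C[C@@](C)(O[Si](C)(C)C)[C@](C)(C(C)=O)[C@H]21 | intermediate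
26 | dilithium salt of 25 (C1 alkoxide, C9 enolate) | [Li]O[C@H]1C[C@H](C)C=C2C=C[C@@](C)(O[Si](C)(C)C)[C@](C)(C(=C)O[Li])[C@H]21 | intermediate (not isolated)
27 | (1S,3S,7R,8R,8aS)-8-(3-hydroxypropanoyl)-3,7,8-trimethyl-7-(trimethylsilyloxy)-1,2,3,7,8,8a-hexahydronaphthalen-1-ol | O[C@H]1C[C@H](C)C=C2C=C[C@@](C)(O[Si](C)(C)C)[C@](C)(C(=O)CCO)[C@H]21 | intermediate
28 | (1S,3S,7R,8R,8aS)-3,7,8-trimethyl-8-[3-(triethylsilyloxy)propanoyl]-7-(trimethylsilyloxy)-1,2,3,7,8,8a-hexahydronaphthalen-1-ol | O[C@H]1C[C@H](C)C=C2C=C[C@@](C)(O[Si](C)(C)C)[C@](C)(C(=O)CCO[Si](CC)(CC)CC)[C@H]21 | intermediate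
29 | but-2-yn-1-ol | CC#CCO | starting material
30 | sodium 2,2-bis(2-methoxyethoxy)-3-methyl-2,5-dihydro-1,2-oxaaluminol-2-uide | CC1=CCO[Al-]1(OCCOC)OCCOC.[Na+] | intermediate (not isolated)
31 | (Z)-3-iodobut-2-en-1-ol | C/C(I)=C/CO | intermediate
32 | (Z)-3-iodobut-2-enal | C/C(I)=C/C=O | intermediate
33 | ethyl (2E,4Z)-5-iodohexa-2,4-dienoate | C/C(I)=C/C=C/C(=O)OCC | intermediate
34 | (2E,4Z)-5-iodohexa-2,4-dienoic acid | C/C(I)=C/C=C/C(=O)O | intermediate
35 | O-[(2E,4Z)-5-iodohexa-2,4-dienoyl]-N,N′-dicyclohexylisourea | C/C(I)=C/C=C/C(=O)OC(=NC1CCCCC1)NC1CCCCC1 | intermediate (not isolated)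
36 | 2-(trimethylsilyl)ethyl (2E,4Z)-5-iodohexa-2,4-dienoate | C/C(I)=C/C=C/C(=O)OCC[Si](C)(C)C | intermediate
37 | prop-2-yn-1-ol | C#CCO | starting material
38 | (E)-3-(tributylstannyl)prop-2-en-1-ol | CCCC[Sn](CCCC)(CCCC)/C=C/CO | intermediate
39 | (E)-3-(tributylstannyl)prop-2-enal | CCCC[Sn](CCCC)(CCCC)/C=C/C=O | intermediate
40 | (2E,4E)-2-methyl-5-(tributylstannyl)penta-2,4-dienal | CCCC[Sn](CCCC)(CCCC)/C=C/C=C(\C)C=O | intermediate
41 | propanoyl chloride | CCC(Cl)=O | starting material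
42 | (4R)-4-benzyl-3-propanoyl-1,3-oxazolidin-2-one | CCC(=O)N1[C@H](Cc2ccccc2)COC1=O | intermediate
43 | O-trimethylsilyl ether of 44 | CCCC[Sn](CCCC)(CCCC)/C=C/C=C(\C)[C@H](O[Si](C)(C)C)[C@H](C)C(=O)N1[C@H](Cc2ccccc2)COC1=O | intermediate (not isolated)
44 | (4R)-4-benzyl-3-[(2S,3R,4E,6E)-3-hydroxy-2,4-dimethyl-7-(tributylstannyl)hepta-4,6-dienoyl]-1,3-oxazolidin-2-one | CCCC[Sn](CCCC)(CCCC)/C=C/C=C(\C)[C@H](O)[C@H](C)C(=O)N1[C@H](Cc2ccccc2)COC1=O | intermediate
45 | (4R)-4-benzyl-3-[(2S,3R,4E,6E)-2,4-dimethyl-3-(triethylsilyloxy)-7-(tributylstannyl)hepta-4,6-dienoyl]-1,3-oxazolidin-2-one | CCCC[Sn](CCCC)(CCCC)/C=C/C=C(\C)[C@H](O[Si](CC)(CC)CC)[C@H](C)C(=O)N1[C@H](Cc2ccccc2)COC1=O | intermediate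
46 | lithium (2S,3R,4E,6E)-2,4-dimethyl-3-(triethylsilyloxy)-7-(tributylstannyl)hepta-4,6-dieneperoxoate | CCCC[Sn](CCCC)(CCCC)/C=C/C=C(\C)[C@H](O[Si](CC)(CC)CC)[C@H](C)C(=O)O[O-].[Li+] | intermediate (not isolated)
47 | (2S,3R,4E,6E)-2,4-dimethyl-3-(triethylsilyloxy)-7-(tributylstannyl)hepta-4,6-dienoic acid | CCCC[Sn](CCCC)(CCCC)/C=C/C=C(\C)[C@H](O[Si](CC)(CC)CC)[C@H](C)C(=O)O | intermediate
48 | (2S,3R,4E,6E,8Z,10E)-2,4,8-trimethyl-12-oxo-3-(triethylsilyloxy)-12-[2-(trimethylsilyl)ethoxy]dodeca-4,6,8,10-tetraenoic acid | CC(=C/C=C/C(=O)OCC[Si](C)(C)C)/C=C/C=C(\C)[C@H](O[Si](CC)(CC)CC)[C@H](C)C(=O)O | intermediate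
49 | mixed anhydride of 48 and 2,4,6-trichlorobenzoic acid | CC(=C/C=C/C(=O)OCC[Si](C)(C)C)/C=C/C=C(\C)[C@H](O[Si](CC)(CC)CC)[C@H](C)C(=O)OC(=O)c1c(Cl)cc(Cl)cc1Cl | intermediate (not isolated)
50 | protected calbistrin D: 12′-[2-(trimethylsilyl)ethyl] ester, 3′-O- and 11-O-triethylsilyl, 7-O-trimethylsilyl | CC(=C/C=C/C(=O)OCC[Si](C)(C)C)/C=C/C=C(\C)[C@H](O[Si](CC)(CC)CC)[C@H](C)C(=O)O[C@H]1C[C@H](C)C=C2C=C[C@@](C)(O[Si](C)(C)C)[C@](C)(C(=O)CCO[Si](CC)(CC)CC)[C@H]21 | intermediate
51 | calbistrin D | CC(=C/C=C/C(=O)O)/C=C/C=C(\C)[C@H](O)[C@H](C)C(=O)O[C@H]1C[C@H](C)C=C2C=C[C@@](C)(O)[C@](C)(C(=O)CCO)[C@H]21 | target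

**Totals**
Total step count: 34. Longest linear sequence: 19 steps (steps 3–19, then 33 and 34).

**Steps most likely to fail**

Step 9, the furan Diels–Alder reaction, has to join two fully substituted carbons (C7–C8) and may stall or revert. The fallback uses an alkyne dienophile and brings in the C8 methyl afterwards. It sets out from aldehyde 11: the dilithium derivative of 1 (2 n-BuLi, THF, −78 °C) adds to 11 to give (7S,8R)-8-(tert-butyldimethylsilyloxy)-7-methyl-8-(5-methylfuran-2-yl)oct-3-yne-2,5-diol F1 (carbinol epimers). Dess–Martin oxidation of both carbinols gives the ynedione F2, whose doubly activated triple bond adds to the furan at or just above rt to give the oxanorbornadiene enedione F3. Me2CuLi/Me3SiCl (THF, −78 °C) then delivers the methyl group to C8 from the exo face (the face of the oxygen bridge); the ring enone is locked s-cis and C8a is the more hindered carbon. Protonation at C8a with brief Et3N equilibration to the exo-fused junction comes back to the route at 15.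

Step 18, the lithium-enolate aldol with gaseous formaldehyde, risks low conversion, double addition and dehydration. The fallback is a Lewis-acid Mukaiyama hydroxymethylation in water. It sets out from 25: LiN(i-Pr)2 then Me3SiCl gives the C1-O-silylated kinetic silyl enol ether F4. Aqueous formaldehyde with Yb(OTf)3 (THF/H2O, rt) hydroxymethylates the enol ether and hydrolyses the C1 O-silyl group, while the hindered tertiary C7 silyl ether stays; this comes back to the route at 27.

Step 33, the esterification, acylates a hindered axial alcohol with an epimerisable, polyene-bearing acid. The fallback changes the order of bond formation. It sets out from 28 and 47: Yamaguchi esterification with the shorter, more robust stannane acid 47 (which tolerates more forcing acylation) gives the C1 ester F5 carrying the dienylstannane. Stille coupling of it with 36 (PdCl2(MeCN)2, DMF, rt, dark) builds the tetraene on the decalin and comes back to the route at 50.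

**Further compounds**
F1 | step 9 | (7S,8R)-8-(tert-butyldimethylsilyloxy)-7-methyl-8-(5-methylfuran-2-yl)oct-3-yne-2,5-diol (carbinol epimers) | CC(O)C#CC(O)C[C@H](C)[C@@H](O[Si](C)(C)C(C)(C)C)c1ccc(C)o1
F2 | step 9 | (7S,8R)-8-(tert-butyldimethylsilyloxy)-7-methyl-8-(5-methylfuran-2-yl)oct-3-yne-2,5-dione | CC(=O)C#CC(=O)C[C@H](C)[C@@H](O[Si](C)(C)C(C)(C)C)c1ccc(C)o1
F3 | step 9 | (3S,4R,4aS,7R)-8-acetyl-4-(tert-butyldimethylsilyloxy)-3,7-dimethyl-3,4-dihydro-2H-4a,7-epoxynaphthalen-1(7H)-one | O=C1C[C@H](C)[C@@H](O[Si](C)(C)C(C)(C)C)[C@]23O[C@](C)(C=C2)C(C(C)=O)=C13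
F4 | step 18 | (1S,3S,7R,8S,8aS)-3,7,8-trimethyl-1,7-bis(trimethylsilyloxy)-8-[1-(trimethylsilyloxy)ethenyl]-1,2,3,7,8,8a-hexahydronaphthalene | C[Si](C)(C)O[C@H]1C[C@H](C)C=C2C=C[C@@](C)(O[Si](C)(C)C)[C@](C)(C(=C)O[Si](C)(C)C)[C@H]21
F5 | step 33 | (1S,3S,7R,8R,8aS)-3,7,8-trimethyl-8-[3-(triethylsilyloxy)propanoyl]-7-(trimethylsilyloxy)-1,2,3,7,8,8a-hexahydronaphthalen-1-yl (2S,3R,4E,6E)-2,4-dimethyl-3-(triethylsilyloxy)-7-(tributylstannyl)hepta-4,6-dienoate | CCCC[Sn](CCCC)(CCCC)/C=C/C=C(\C)[C@H](O[Si](CC)(CC)CC)[C@H](C)C(=O)O[C@H]1C[C@H](C)C=C2C=C[C@@](C)(O[Si](C)(C)C)[C@](C)(C(=O)CCO[Si](CC)(CC)CC)[C@H]21
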